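## Structural features

Numbering used throughout: C1 is the lactone carbonyl, C2 its methylene, C3 the peroxy methine, C4 the quaternary carbon bearing the lactone oxygen, C5 the ring methylene, C6 the quaternary peroxy carbon, C7–C14 the side chain (C14 benzylic).

The core is a 1,2-dioxane (O–O, C3, C4, C5, C6) cis-fused through the C3–C4 bond to a γ-lactone (O, C1, C2, C3, C4). C3 and C4 are adjacent stereocentres at the ring fusion and C6 is 1,3 to C4 across C5; the methyl groups on C4 and C6 lie on one face of the dioxane, while the C2 arm, the lactone oxygen and the C7 chain lie on the other. C8 is an isolated methyl-bearing centre on the chain, 1,3 to C6 (3S,4S,6R,8R overall). From C9 the chain runs into a (10E,12E)-10,12-dimethyl-1,3-diene that ends in the C14 benzyl group. The fragile groups are: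
- the O–O bond (phosphines, hydrides, low-valent metals, a carbon radical next to it);
- the C3–O bond, which is β to the lactone carbonyl and open to base-induced elimination;
- the lactone itself;
- the electron-rich side-chain diene, which would not survive singlet oxygen, electrophilic iodine or stannyl radicals.

The real difficulty is to put oxygen on the two fully substituted carbons C4 and C6 with the right relative configuration while making the O–O bond, and to relate this array to C8, which is too remote to steer anything. The key step exploits that the peroxide oxygens sit on C3 and C6, 1,4 to each other across C4–C5: the dioxane is the lactonised, reduced form of a 3,6-dihydro-1,2-dioxine, that is of a C3=C4–C5=C6 diene plus O2, and the C4=C5 alkene left by the cycloaddition is exactly where the C1 carboxyl on the C3 arm must deliver the lactone oxygen.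

## Logic of the disconnections

24 ⇒ 20 + 23. The C11–C12 single bond between the two trisubstituted alkenes of the side-chain diene is cut. The diene cannot coexist with singlet oxygen, electrophilic iodine or stannyl radicals, so it must be completed after all of them. Cutting in its middle splits 24 into the finished bicyclic core 20 and a four-carbon aryl piece 23 that takes one step to make. The forward coupling must keep both alkene geometries, and its palladium catalyst and base must leave the O–O bond and the lactone alone.

20 ⇒ 19 ⇒ 18 ⇒ 17 ⇒ 16. In 20 the C11–B and C10–CH3 bonds are removed together (both come from one syn addition across the C10≡C11 triple bond of 19), then C11 itself (one-carbon homologation of the C10 aldehyde 18), then the oxidation level and the silyl group at C10. This reduces the side chain to a protected primary alcohol that is inert in all earlier steps. The demand is heavy: a boryl-copper species and an alkoxide must add to the alkyne faster than they attack the peroxide or enolise the lactone, and the homologation must get by with a weak base.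

16 ⇒ 15 ⇒ 14. The C5–H bond is traced to a C5–I bond and the C4–O lactone bond is cut, opening the lactone to the C3 acetic acid arm and a C4=C5 alkene. The alkene left by the cycloaddition is thus used, and C4 needs no reagent control, because the carboxyl group can only reach C4 from the face that carries the C3 arm. The forward steps demand Markovnikov 5-exo delivery of oxygen to C4 and a hydrogen-atom donor fast enough to quench the C5 radical before it attacks the neighbouring O–O bond.

14 ⇒ 12 + 13. The C3–O and C6–O bonds are cut in one retro-[4+2] step, which removes the ring, the peroxide and two stereocentres and leaves an open-chain (3E,5E)-dienoic acid. This is the largest simplification of the route: a bicyclic stereochemical problem becomes a problem of alkene geometry. The forward step must prefer cycloaddition to the ene reaction although C6 is fully substituted, needs both alkenes E so that the C2 and C7 arms come out cis, and cannot be expected to distinguish the diene faces, so a separation follows. 12 is kept as the free acid, so that lactonisation needs no deprotection and no base is applied once the O–O bond exists. Its C10 oxygen carries a silyl group that tolerates light, oxygen, iodine and tin hydride and leaves under buffered fluoride.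

12 ⇒ 7 + 11. The C4–C5 single bond of the diene is cut, so that each trisubstituted alkene is made separately with its geometry fixed by a syn addition to an alkyne. 11 already has C1 at the acid oxidation level. Under the basic coupling conditions it is a carboxylate, which does not enolise, so the skipped dienoic acid never sees an ester hydrolysis or an alcohol oxidation that could move the C3=C4 double bond into conjugation. The coupling has to work with a free carboxylate and two hindered alkenyl partners.

7 ⇒ 5 ⇒ 3 ⇒ 2 ⇒ 1. In 7 the C5–I and C6–CH3 bonds go back to the terminal alkyne of 5 (through 6). The alkyne carbon C5 is removed to reach the ester carbon of 3 (through 4), and the silyl ether and carbinol go back to the carboxyl group of 1. C8, the one stereocentre the route cannot create, is bought with 1, whose two differentiated carboxyl groups become the two arms: the acid arm is reduced to C9–C10 and the ester arm is homologated to C7–C6≡C5. The forward steps must reduce the acid and not the ester, and must add methyl to C6 and the metal to C5 in a syn fashion.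

11 ⇒ 10 ⇒ 9 ⇒ 8. The C1 oxidation level is stepped down to the alcohol, and the C4–B and C3–H bonds are removed together, which leads to a commercial alkynol. The forward hydroboration must put boron on the methyl-bearing alkyne carbon and add syn, so that boron, and later C5, is trans to the C2 arm.

23 ⇒ 21. The C12–I and C13–H bonds are removed together (through 22). The forward hydrometalation must place the metal on the methyl-bearing carbon of an unsymmetrical alkyne and add syn, which makes the later C11–C12 bond trans to C14.

## Other disconnections considered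

Alternative 1: The cut removes three bonds at once, C6–O, C5–C6 and C4–O, and leads back to the acyclic hydroperoxy keto ester A1. In A1 the C3 hydroperoxide and the isopropenyl group (C4, C5) sit on the acyl part, and the C6 methyl ketone hangs on the C10 alcohol part of the same ester. In the forward sense a Lewis acid (TMSOTf or Sc(OTf)3) would condense the hydroperoxide with the ketone to a peroxycarbenium ion, the C5 methylene would attack C6 in a Prins closure of the 1,2-dioxane, and the ester carbonyl would trap the tertiary C4 cation. Water would then release the C10 alcohol and leave the lactone, giving A2, which has the constitution and configuration of 17.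
- In its favour: both rings, both quaternary centres and three bonds would arise in one flask, and no tin, iodine or photochemistry is needed. The product is the alcohol that the chosen route reaches only three steps after its cycloaddition, so on step economy after O–O introduction this plan is the better one. Because C6 is attacked inside a ring that contains C8, the tether could in principle relay C8 to C6, a handle on the facial problem that the chosen plan lacks.
- Against it here: the secondary allylic hydroperoxide at C3 must itself be a single enantiomer; an ene reaction would give it racemic, which only moves the separation problem to C3. Allylic hydroperoxides are prone to Hock cleavage under the very acids that generate the peroxycarbenium ion. That ion has to form inside an eleven-membered ring in competition with oligomers. The configuration at C6 would rest on a macrocyclic transition state that cannot be predicted with confidence. The final hydrolysis must expel the C10 alcohol and not reopen the C4–O bond.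
- Comparison: structurally more convergent and mechanistically more ambitious, but it stacks three uncertain events where the chosen plan has one uncertain cycloaddition followed by well-precedented steps.

Alternative 2: The cut is the C2–C3 bond of the lactone; the precursor is the diazoacetate A3 of a monocyclic 1,2-dioxan-4-ol in which C3 is still a peroxy methylene. In the forward sense Rh2(OAc)4 (or the tetraacetamidate Rh2(acam)4) would generate the carbenoid, which inserts into the C3–H bond cis to the ester oxygen through a five-membered transition state. This would form C2–C3, the C3 stereocentre and the lactone in one step and give A4, identical in structure with 16.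
- In its favour: a C–H bond next to oxygen is activated for insertion, and five-membered closure is the normal preference of acetate carbenoids. Only the cis-fused product can form, so C3 would be set by C4 without reagent control. The conditions are neutral, catalytic and free of tin, selenium and iodine. On reagent burden and on the way C3 is set this plan is the equal or the better of the chosen one, and from A4 onwards the two plans coincide.
- Against it here: the disconnection does not touch the hard part. A 1,2-dioxane with the tertiary C4 alcohol and the quaternary C6 in the right relative configuration must be built first, whereas the chosen plan gets C4 for nothing from the tether. The acceptor-only carbenoid has two other 1,5-related C–H sites (the C5 methylene and the C4 methyl group) and the peroxide lone pairs within reach, so insertion at C5, ylide formation at oxygen and O–O cleavage would compete. The second oxygen makes the C3–H bond less hydridic than in an ordinary ether. Esterifying a hindered tertiary alcohol as its diazoacetate costs extra steps.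
- Comparison: a cleaner final ring closure, paid for with a higher step count and less secure chemoselectivity.

Alternative 3: The cut is the C4–O bond; the precursor is the saturated dioxane acid A5, with a tertiary C4–H bond on the face where the lactone oxygen has to appear. In the forward sense Mn(CF3SO3)2(pdp) and H2O2 in a fluorinated alcohol would bind the carboxylate, abstract the γ hydrogen at C4 and return oxygen from the bound carboxylate with retention, closing the lactone and giving the acetate A6.
- In its favour: the tertiary γ C–H bond is the electronically and geometrically preferred site of carboxylate-directed oxidation, and retention makes the outcome at C4 predictable. The oxidant is H2O2 and neither halogen nor tin is used, so in atom economy and reagent toxicity this plan is better than iodolactonisation followed by tin hydride. In step count for the lactone (one reduction of the dihydrodioxine alkene plus one oxidation, against iodolactonisation plus deiodination) it is the equal of the chosen plan.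
- Against it here: A5 already needs the C4 configuration. That means a face-selective, O–O-sparing reduction of the C4=C5 alkene of a dihydrodioxine such as 14 (diimide at best) with nothing to control the face, whereas the carboxyl tether of the chosen plan can only deliver oxygen cis. The chain carries a second tertiary C–H bond at C8 and the α-peroxy C3–H bond, both open to the non-directed pathway even with the deactivating acetate. Divalent manganese with H2O2 is a one-electron redox pair that may cleave the O–O bond.
- Comparison: the chosen plan is stereochemically safer at C4 and gentler on the peroxide, at the price of stoichiometric tin.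

Key step: step 9

Assumption: the two diastereomers that arise in step 9 from attack on the two faces of the diene are taken to be separable by chromatography at 14 or, failing that, as the iodolactones after step 10.

## Route

Step 1
Reactants: 1 methyl hydrogen (R)-3-methylglutarate
Product: 2 methyl (3R)-5-hydroxy-3-methylpentanoate
Conditions: BH3·SMe2 (1.2 equiv), THF, 0 °C → rt; MeOH quench
Reagents that add atoms: none
Why: Borane reduces the free carboxylic acid through its acyloxyborane much faster than the methyl ester, so only the acid arm becomes the C10 carbinol (chemoselective borane reduction); C8 is not touched.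

Step 2
Reactants: 2 methyl (3R)-5-hydroxy-3-methylpentanoate
Product: 3 methyl (3R)-5-[(tert-butyldimethylsilyl)oxy]-3-methylpentanoate
Conditions: TBSCl, imidazole, CH2Cl2, 0 °C → rt
Reagents that add atoms: tert-butyldimethylsilyl chloride, CC(C)(C)[Si](C)(C)Cl
Why: Routine silylation of a primary alcohol; protecting at once prevents lactonisation of the δ-hydroxy ester.

Step 3
Reactants: 3 methyl (3R)-5-[(tert-butyldimethylsilyl)oxy]-3-methylpentanoate
Product: 5 tert-butyldimethyl{[(3S)-3-methylhex-5-yn-1-yl]oxy}silane, via aldehyde 4 (not isolated)
Conditions: iBu2AlH (1.05 equiv), CH2Cl2, −78 °C; then MeOH, dimethyl (1-diazo-2-oxopropyl)phosphonate, K2CO3, −78 °C → rt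
Reagents that add atoms: dimethyl (1-diazo-2-oxopropyl)phosphonate, COP(=O)(OC)C(=[N+]=[N-])C(C)=O
Why: At −78 °C the hydride stops at the aluminium hemiacetal, which releases aldehyde 4 in the methanolic base, where it is homologated in the same flask by the Ohira–Bestmann reagent (Seyferth–Gilbert-type olefination and 1,2-shift). C8 is β to the carbonyl and cannot epimerise; the descriptor changes from R to S only because the priorities change.

Step 4
Reactants: 5 tert-butyldimethyl{[(3S)-3-methylhex-5-yn-1-yl]oxy}silane
Product: 7 tert-butyl{[(3S,5E)-6-iodo-3,5-dimethylhex-5-en-1-yl]oxy}dimethylsilane, via alkenylalane 6 (not isolated)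
Conditions: AlMe3 (2.5 equiv), Cp2ZrCl2 (0.25 equiv), CH2Cl2, 0 °C → rt; then [I][I], THF, −30 → 0 °C
Reagents that add atoms: trimethylaluminium, C[Al](C)C; iodine, [I][I]
Why: Zirconium-catalysed Negishi carboalumination adds methyl and aluminium syn across the terminal alkyne with methyl on the internal carbon, and iodinolysis of the C–Al bond goes with retention, which fixes the later 5E geometry.

Step 5
Reactants: 8 pent-3-yn-1-ol
Product: 9 (3Z)-4-(4,4,5,5-tetramethyl-1,3,2-dioxaborolan-2-yl)pent-3-en-1-ol (boron trans to the hydroxyethyl arm)
Conditions: B2pin2 (1.1 equiv), CuCl (5 mol %), Xantphos (5 mol %), NaOtBu (10 mol %), MeOH (2 equiv), THF, rt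
Reagents that add atoms: bis(pinacolato)diboron, CC1(C)OB(OC1(C)C)B1OC(C)(C)C(C)(C)O1
Why: Copper-catalysed formal hydroboration: the boryl-copper species adds syn with boron on the less hindered, methyl-bearing carbon (copper on C3, next to the oxygen-bearing arm), and methanol protonates the C–Cu bond with retention, so boron ends up trans to the C2 arm.

Step 6
Reactants: 9 (3Z)-4-(4,4,5,5-tetramethyl-1,3,2-dioxaborolan-2-yl)pent-3-en-1-ol
Product: 10 (3Z)-4-(4,4,5,5-tetramethyl-1,3,2-dioxaborolan-2-yl)pent-3-enal
Conditions: Dess–Martin periodinane, NaHCO3, CH2Cl2, 0 °C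
Reagents that add atoms: none
Why: Buffered Dess–Martin oxidation is mild enough for a β,γ-unsaturated aldehyde and does not touch the alkenyl boronate; the crude aldehyde is used at once.

Step 7
Reactants: 10 (3Z)-4-(4,4,5,5-tetramethyl-1,3,2-dioxaborolan-2-yl)pent-3-enal
Product: 11 (3Z)-4-(4,4,5,5-tetramethyl-1,3,2-dioxaborolan-2-yl)pent-3-enoic acid
Conditions: NaClO2, NaH2PO4, 2-methyl-2-butene (excess), tBuOH/H2O, 0 °C → rt
Reagents that add atoms: sodium chlorite, [Na+].[O-]Cl=O
Why: Pinnick oxidation takes the aldehyde to the acid without moving the double bond; chlorite at pH 3–4 is not expected to oxidise the C–B bond, and the alkene scavenger removes HOCl.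

Step 8
Reactants: 7 tert-butyl{[(3S,5E)-6-iodo-3,5-dimethylhex-5-en-1-yl]oxy}dimethylsilane; 11 (3Z)-4-(4,4,5,5-tetramethyl-1,3,2-dioxaborolan-2-yl)pent-3-enoic acid
Product: 12 (3E,5E,8S)-10-[(tert-butyldimethylsilyl)oxy]-4,6,8-trimethyldeca-3,5-dienoic acid
Conditions: PdCl2(dppf) (5 mol %), K3PO4 (aq., 4 equiv), THF, 50 °C; work-up at pH 4
Reagents that add atoms: none
Why: Suzuki–Miyaura coupling forms C4–C5 with retention at both alkenyl partners and so gives the (3E,5E)-diene. Under the basic conditions C1 is a carboxylate, which cannot enolise, so the skipped diene should not slip into conjugation.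

Step 9
Reactants: 12 (3E,5E,8S)-10-[(tert-butyldimethylsilyl)oxy]-4,6,8-trimethyldeca-3,5-dienoic acid; 13 dioxygen
Product: 14 2-[(3S,6R)-6-{(2R)-4-[(tert-butyldimethylsilyl)oxy]-2-methylbutyl}-4,6-dimethyl-3,6-dihydro-1,2-dioxin-3-yl]acetic acid (C2 arm and C7 chain cis)
Conditions: O2, tetraphenylporphyrin (1 mol %), CH2Cl2, visible light (white LED or halogen lamp), −78 °C
Reagents that add atoms: dioxygen (compound 13), O=O
Why: Triplet-excited tetraphenylporphyrin transfers its energy to O2, and the singlet oxygen adds across C3 and C6 of the cisoid diene in a suprafacial [4+2] cycloaddition that makes both C–O bonds in one event and leaves the C4=C5 alkene; the closest known reaction type is the singlet-oxygen endoperoxidation of acyclic 1,3-dienes to 3,6-dihydro-1,2-dioxines. The six-membered ring is closed by the cycloaddition itself, with no separate ring-closing attack. The relative configuration at C3 and C6 is controlled by the diene geometry: in the (3E,5E) isomer the C2 arm and the C7 chain are both outside substituents and must end up cis. The absolute sense is not controlled, because C8 is insulated from the diene by C7, so 14 should form with its (3R,6S) diastereomer in comparable amounts and is separated by chromatography, here or as the iodolactone after step 10. The step needs cycloaddition to win over the Schenck ene reaction at the C4 and C6 methyl groups and at C7 and C2; the C4 methyl group helps, since in the s-trans conformer it clashes with the inside methyl on C6, which raises the share of the reactive cisoid conformer, and an aprotic solvent at low temperature limits solvent capture of polar intermediates and decay of the peroxides. The diene is the only π system electron-rich enough to react, the silyl ether is inert, and the acid is left free so that no base is needed once the O–O bond exists.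

Step 10
Reactants: 14 2-[(3S,6R)-6-{(2R)-4-[(tert-butyldimethylsilyl)oxy]-2-methylbutyl}-4,6-dimethyl-3,6-dihydro-1,2-dioxin-3-yl]acetic acid
Product: 15 (3R,4S,4aR,7aS)-3-{(2R)-4-[(tert-butyldimethylsilyl)oxy]-2-methylbutyl}-4-iodo-3,4a-dimethyltetrahydrofuro[3,2-c][1,2]dioxin-6(3H)-one (iodine on C5, trans to the lactone oxygen)
Conditions: [I][I] (3 equiv), NaHCO3 (aq.), MeCN, 0 °C, dark
Reagents that add atoms: iodine, [I][I]
Why: Iodolactonisation: the iodonium ion forms reversibly on C4=C5 and only the one anti to the C3 acetic acid arm is productive; 5-exo attack of the carboxylate at the more substituted C4 gives the cis-fused γ-lactone and sets C4, with iodine trans on C5.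

Step 11
Reactants: 15 (3R,4S,4aR,7aS)-3-{(2R)-4-[(tert-butyldimethylsilyl)oxy]-2-methylbutyl}-4-iodo-3,4a-dimethyltetrahydrofuro[3,2-c][1,2]dioxin-6(3H)-one
Product: 16 (3R,4aS,7aS)-3-{(2R)-4-[(tert-butyldimethylsilyl)oxy]-2-methylbutyl}-3,4a-dimethyltetrahydrofuro[3,2-c][1,2]dioxin-6(3H)-one
Conditions: Bu3SnH (1.3 equiv, slow addition), PhSeSePh (10 mol %), Et3B/air (cat.), toluene, 0 °C → rt
Reagents that add atoms: none
Why: Radical deiodination: iodine abstraction by the stannyl radical is far faster than its attack on O–O, and benzeneselenol formed in the flask hands hydrogen to the C5 radical at close to the diffusion limit (polarity-reversal catalysis), which should outrun attack of that radical on the adjacent peroxide. The C5 stereocentre is erased.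

Step 12
Reactants: 16 (3R,4aS,7aS)-3-{(2R)-4-[(tert-butyldimethylsilyl)oxy]-2-methylbutyl}-3,4a-dimethyltetrahydrofuro[3,2-c][1,2]dioxin-6(3H)-one
Product: 17 (3R,4aS,7aS)-3-[(2R)-4-hydroxy-2-methylbutyl]-3,4a-dimethyltetrahydrofuro[3,2-c][1,2]dioxin-6(3H)-one
Conditions: HF·pyridine, pyridine, THF, 0 °C → rt
Reagents that add atoms: none
Why: Buffered fluoride cleaves the primary silyl ether under weakly acidic conditions that neither open the lactone nor affect the peroxide.

Step 13
Reactants: 17 (3R,4aS,7aS)-3-[(2R)-4-hydroxy-2-methylbutyl]-3,4a-dimethyltetrahydrofuro[3,2-c][1,2]dioxin-6(3H)-one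
Product: 18 (3S)-4-[(3R,4aS,7aS)-3,4a-dimethyl-6-oxohexahydrofuro[3,2-c][1,2]dioxin-3-yl]-3-methylbutanal (the C10 aldehyde)
Conditions: Dess–Martin periodinane, NaHCO3, CH2Cl2, 0 °C → rt
Reagents that add atoms: none
Why: Dess–Martin oxidation is neutral and non-reducing, so lactone and O–O bond survive; C8 is β to the new carbonyl and keeps its configuration (the descriptor changes by priority only).

Step 14
Reactants: 18 (3S)-4-[(3R,4aS,7aS)-3,4a-dimethyl-6-oxohexahydrofuro[3,2-c][1,2]dioxin-3-yl]-3-methylbutanal
Product: 19 (3R,4aS,7aS)-3,4a-dimethyl-3-[(2R)-2-methylpent-4-yn-1-yl]tetrahydrofuro[3,2-c][1,2]dioxin-6(3H)-one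
Conditions: dimethyl (1-diazo-2-oxopropyl)phosphonate, K2CO3, MeOH, 0 °C, short reaction time
Reagents that add atoms: dimethyl (1-diazo-2-oxopropyl)phosphonate, COP(=O)(OC)C(=[N+]=[N-])C(C)=O
Why: Ohira–Bestmann homologation adds C11 under the mildest base available for this transformation; it is run cold and briefly to limit enolisation of the lactone, the only route to loss of the C3–O bond.

Step 15
Reactants: 19 (3R,4aS,7aS)-3,4a-dimethyl-3-[(2R)-2-methylpent-4-yn-1-yl]tetrahydrofuro[3,2-c][1,2]dioxin-6(3H)-one
Product: 20 (3R,4aS,7aS)-3-[(2R,4E)-2,4-dimethyl-5-(4,4,5,5-tetramethyl-1,3,2-dioxaborolan-2-yl)pent-4-en-1-yl]-3,4a-dimethyltetrahydrofuro[3,2-c][1,2]dioxin-6(3H)-one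
Conditions: B2pin2 (1.2 equiv), MeI (3 equiv), CuCl (10 mol %), Xantphos (10 mol %), NaOtBu (1.2 equiv), THF, 0 °C → rt
Reagents that add atoms: bis(pinacolato)diboron, CC1(C)OB(OC1(C)C)B1OC(C)(C)C(C)(C)O1; iodomethane, CI
Why: Copper-catalysed carboboration: syn borylcupration puts boron on the terminal carbon and copper on C10, and the alkenylcopper is methylated by MeI with retention, which gives the 10E alkenyl boronate. The alkoxide is largely tied up as the diboron ate complex, which limits its contact with the lactone.

Step 16
Reactants: 21 1-phenyl-2-butyne
Product: 23 [(2E)-3-iodobut-2-en-1-yl]benzene, via alkenylzirconocene chloride 22 (not isolated)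
Conditions: Cp2Zr(H)Cl (2.2 equiv), THF, rt → 50 °C; then [I][I], 0 °C
Reagents that add atoms: iodine, [I][I]
Why: Hydrozirconation adds Zr–H syn; with excess reagent and gentle warming the metal settles on the less hindered, methyl-bearing carbon, and iodinolysis with retention gives the (E)-iodide with iodine trans to the benzyl group.

Step 17
Reactants: 20 (3R,4aS,7aS)-3-[(2R,4E)-2,4-dimethyl-5-(4,4,5,5-tetramethyl-1,3,2-dioxaborolan-2-yl)pent-4-en-1-yl]-3,4a-dimethyltetrahydrofuro[3,2-c][1,2]dioxin-6(3H)-one; 23 [(2E)-3-iodobut-2-en-1-yl]benzene
Product: 24 (3R,4aS,7aS)-3,4a-dimethyl-3-[(2R,4E,6E)-2,4,6-trimethyl-8-phenylocta-4,6-dien-1-yl]tetrahydrofuro[3,2-c][1,2]dioxin-6(3H)-one (CNP0272658.1)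
Conditions: PdCl2(dppf) (5 mol %), K3PO4 (aq., 3 equiv), THF, rt; NaH2PO4 (aq.) work-up
Reagents that add atoms: none
Why: Suzuki–Miyaura coupling forms C11–C12 with retention at both alkenes and gives the (10E,12E)-diene; oxidative addition of the alkenyl iodide to zerovalent palladium is much faster than any reaction with a dialkyl peroxide, and the phosphate base with a weakly acidic work-up should keep the lactone closed.

## Compound list

1 | methyl hydrogen (R)-3-methylglutarate | COC(=O)C[C@H](C)CC(=O)O | starting material
2 | methyl (3R)-5-hydroxy-3-methylpentanoate | COC(=O)C[C@H](C)CCO | intermediate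
3 | methyl (3R)-5-[(tert-butyldimethylsilyl)oxy]-3-methylpentanoate | COC(=O)C[C@H](C)CCO[Si](C)(C)C(C)(C)C | intermediate
4 | (3R)-5-[(tert-butyldimethylsilyl)oxy]-3-methylpentanal | O=CC[C@H](C)CCO[Si](C)(C)C(C)(C)C | intermediate (not isolated)
5 | tert-butyldimethyl{[(3S)-3-methylhex-5-yn-1-yl]oxy}silane | C#CC[C@H](C)CCO[Si](C)(C)C(C)(C)C | intermediate
6 | {(1E,4S)-6-[(tert-butyldimethylsilyl)oxy]-2,4-dimethylhex-1-en-1-yl}dimethylalane | C[Al](C)/C=C(\C)C[C@H](C)CCO[Si](C)(C)C(C)(C)C | intermediate (not isolated)
7 | tert-butyl{[(3S,5E)-6-iodo-3,5-dimethylhex-5-en-1-yl]oxy}dimethylsilane | I/C=C(\C)C[C@H](C)CCO[Si](C)(C)C(C)(C)C | intermediate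
8 | pent-3-yn-1-ol | CC#CCCO | starting material
9 | (3Z)-4-(4,4,5,5-tetramethyl-1,3,2-dioxaborolan-2-yl)pent-3-en-1-ol | CC1(C)OB(/C(C)=C/CCO)OC1(C)C | intermediate
10 | (3Z)-4-(4,4,5,5-tetramethyl-1,3,2-dioxaborolan-2-yl)pent-3-enal | CC1(C)OB(/C(C)=C/CC=O)OC1(C)C | intermediate
11 | (3Z)-4-(4,4,5,5-tetramethyl-1,3,2-dioxaborolan-2-yl)pent-3-enoic acid | CC1(C)OB(/C(C)=C/CC(=O)O)OC1(C)C | intermediate
12 | (3E,5E,8S)-10-[(tert-butyldimethylsilyl)oxy]-4,6,8-trimethyldeca-3,5-dienoic acid | CC(C)(C)[Si](C)(C)OCC[C@@H](C)C/C(C)=C/C(C)=C/CC(=O)O | intermediate
13 | dioxygen | O=O | starting material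
14 | 2-[(3S,6R)-6-{(2R)-4-[(tert-butyldimethylsilyl)oxy]-2-methylbutyl}-4,6-dimethyl-3,6-dihydro-1,2-dioxin-3-yl]acetic acid | CC(C)(C)[Si](C)(C)OCC[C@@H](C)C[C@]1(C)C=C(C)[C@H](CC(=O)O)OO1 | intermediate
15 | (3R,4S,4aR,7aS)-3-{(2R)-4-[(tert-butyldimethylsilyl)oxy]-2-methylbutyl}-4-iodo-3,4a-dimethyltetrahydrofuro[3,2-c][1,2]dioxin-6(3H)-one | CC(C)(C)[Si](C)(C)OCC[C@@H](C)C[C@]1(C)[C@@H](I)[C@]2(C)OC(=O)C[C@@H]2OO1 | intermediate
16 | (3R,4aS,7aS)-3-{(2R)-4-[(tert-butyldimethylsilyl)oxy]-2-methylbutyl}-3,4a-dimethyltetrahydrofuro[3,2-c][1,2]dioxin-6(3H)-one | CC(C)(C)[Si](C)(C)OCC[C@@H](C)C[C@]1(C)C[C@]2(C)OC(=O)C[C@@H]2OO1 | intermediate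
17 | (3R,4aS,7aS)-3-[(2R)-4-hydroxy-2-methylbutyl]-3,4a-dimethyltetrahydrofuro[3,2-c][1,2]dioxin-6(3H)-one | OCC[C@@H](C)C[C@]1(C)C[C@]2(C)OC(=O)C[C@@H]2OO1 | intermediate
18 | (3S)-4-[(3R,4aS,7aS)-3,4a-dimethyl-6-oxohexahydrofuro[3,2-c][1,2]dioxin-3-yl]-3-methylbutanal | O=CC[C@@H](C)C[C@]1(C)C[C@]2(C)OC(=O)C[C@@H]2OO1 | intermediate
19 | (3R,4aS,7aS)-3,4a-dimethyl-3-[(2R)-2-methylpent-4-yn-1-yl]tetrahydrofuro[3,2-c][1,2]dioxin-6(3H)-one | C#CC[C@@H](C)C[C@]1(C)C[C@]2(C)OC(=O)C[C@@H]2OO1 | intermediate
20 | (3R,4aS,7aS)-3-[(2R,4E)-2,4-dimethyl-5-(4,4,5,5-tetramethyl-1,3,2-dioxaborolan-2-yl)pent-4-en-1-yl]-3,4a-dimethyltetrahydrofuro[3,2-c][1,2]dioxin-6(3H)-one | CC1(C)OB(/C=C(\C)C[C@@H](C)C[C@]2(C)C[C@]3(C)OC(=O)C[C@@H]3OO2)OC1(C)C | intermediate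
21 | 1-phenyl-2-butyne | CC#CCc1ccccc1 | starting material
22 | chlorobis(cyclopentadienyl)[(2E)-4-phenylbut-2-en-2-yl]zirconium | Cl[Zr](C1C=CC=C1)(C1C=CC=C1)/C(C)=C/Cc1ccccc1 | intermediate (not isolated)
23 | [(2E)-3-iodobut-2-en-1-yl]benzene | C/C(I)=C\Cc1ccccc1 | intermediate
24 | (3R,4aS,7aS)-3,4a-dimethyl-3-[(2R,4E,6E)-2,4,6-trimethyl-8-phenylocta-4,6-dien-1-yl]tetrahydrofuro[3,2-c][1,2]dioxin-6(3H)-one | CC(=C\Cc1ccccc1)/C=C(\C)C[C@@H](C)C[C@]1(C)C[C@]2(C)OC(=O)C[C@@H]2OO1 | target

## Step count and uncertain steps

Total: 17 steps. Longest linear sequence: 13 steps (steps 1–4, 8–15 and 17). Steps 5–7 and step 16 are side branches.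

Step 9 (key step). The most likely failure is hydrogen abstraction by singlet oxygen (ene reaction at the C6 and C4 methyl groups or at C7) overtaking cycloaddition, because the reactive cisoid conformer has a methyl group inside. In addition, attack on the two diene faces is unbiased, so half of the cycloadduct is lost on separation. Fallback (sets out from 12, returns at 17):
- PhSeCl (CH2Cl2, −78 °C) forms the seleniranium ion at C3=C4, which the carboxylate opens at the allylic tertiary C4 to give the 3-(phenylselanyl) γ-lactone F1.
- H2O2 oxidation and syn elimination of the selenoxide toward C2 give the butenolide F2.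
- Mukaiyama–Isayama hydroperoxysilylation (Co(thd)2 cat., thd = 2,2,6,6-tetramethylheptane-3,5-dionate, O2, Et3SiH) puts the silyl peroxide on C6 by hydrogen-atom transfer to C5, giving the triethylsilyl peroxide F3.
- Catalytic HCl in MeOH removes both silyl groups to give the hydroperoxide F4, and Et2NH in CF3CH2OH closes the dioxane by 6-exo oxa-Michael addition of the hydroperoxide to C3 of the butenolide, giving 17.

This makes the O–O bond from ground-state oxygen and avoids the ene problem, but C4 and C6 would form without control, so 17 would have to be separated from its isomers.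

Step 15. The most likely failure is reduction of the O–O bond by the boryl-copper species or by the diboron–alkoxide adduct, or alkoxide-induced enolisation of the lactone with loss of the C3–O bond, before the alkyne has reacted. Fallback (sets out from 19 and 23, returns at 24):
- Water-accelerated zirconium-catalysed carboalumination of 19 (AlMe3, Cp2ZrCl2 cat., H2O 1 equiv, CH2Cl2, −20 °C) gives the alkenylalane F5 (not isolated), and iodinolysis gives the (E)-alkenyl iodide F6.
- 23 is converted by Miyaura borylation (B2pin2, PdCl2(dppf), KOPh, toluene, 50 °C) into the alkenyl boronate F7.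
- Suzuki coupling of F6 with F7 under the conditions of step 17 gives 24.

The polarity of the last coupling is reversed and no boryl-copper species or stoichiometric alkoxide meets the peroxide, at the cost of a short low-temperature exposure to AlMe3.

Step 14. The most likely failure is base-mediated damage during the carbonate/methanol homologation: enolisation of the lactone followed by β-elimination of the C3–O bond, or methanolysis of the lactone. Fallback (sets out from 18, returns at 20):
- Chemoselective methyl transfer to the aldehyde with MeTi(OiPr)3 (THF, −40 °C) gives the secondary alcohol F8 (both carbinol epimers).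
- Dess–Martin oxidation gives the methyl ketone F9.
- Boron–Wittig olefination with LiCH(Bpin)2 (from CH2(Bpin)2 and lithium 2,2,6,6-tetramethylpiperidide, THF, −78 °C) converts the ketone directly into 20.

No alkyne and no carbonate/methanol are involved, and steps 14 and 15 are both bypassed. The geometric selectivity in the olefination of a methyl ketone is expected to be modest, so the 10Z isomer would have to be removed.

Step 11. The most likely failure is intramolecular attack of the C5 radical on the neighbouring O–O bond (epoxide formation with release of an alkoxyl radical) competing with hydrogen transfer. Fallback (sets out from 14, returns at 17): direct proton-initiated lactonisation with TfOH (5–10 mol %) in CH2Cl2 at 0 °C. C5 is protonated, the tertiary C4 cation is captured by the carboxyl group on the face of the C3 arm, and a methanol quench completes loss of the silyl group. 17 is thus reached without halogen or radical and steps 10–12 are bypassed. The risk moves to acid-induced ionisation of the allylic C6–O bond, which is why this is not the first choice.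

Step 5. The most likely failure is addition of the boryl-copper species with the opposite regiochemistry (boron on C3), which would give regioisomers that are hard to separate and would carry through the coupling. Fallback (sets out from 8 and 5, returns at 12):
- 8 is silylated (TBSCl, imidazole) to the silyl ether F10.
- Hydrozirconation with excess Cp2Zr(H)Cl at 50 °C, which lets the metal equilibrate to the methyl-bearing carbon, gives the alkenylzirconocene chloride F11 (not isolated), and iodinolysis gives the (E)-iodide F12.
- CrO3/H2SO4 in acetone (Jones oxidation) removes the silyl group and oxidises the carbinol to (E)-4-iodopent-3-enoic acid F13.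
- Alkyne 5 is converted by the CuCl-catalysed methylboration of step 15 into the alkenyl boronate F14.
- Suzuki coupling of F13 with F14 under the conditions of step 8 gives 12.

The regiochemistry then rests on a thermodynamically controlled hydrozirconation and on a terminal alkyne, and the polarity of the coupling is reversed.

## Further compounds

F1 | step 9 | 5-{(1E,4S)-6-[(tert-butyldimethylsilyl)oxy]-2,4-dimethylhex-1-en-1-yl}-5-methyl-4-(phenylselanyl)dihydrofuran-2(3H)-one (lactone centres not controlled) | O=C1CC([Se]c2ccccc2)C(C)(/C=C(\C)C[C@H](C)CCO[Si](C)(C)C(C)(C)C)O1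
F2 | step 9 | 5-{(1E,4S)-6-[(tert-butyldimethylsilyl)oxy]-2,4-dimethylhex-1-en-1-yl}-5-methylfuran-2(5H)-one (C5 of the furanone not controlled) | O=C1C=CC(C)(/C=C(\C)C[C@H](C)CCO[Si](C)(C)C(C)(C)C)O1
F3 | step 9 | 5-{(4R)-6-[(tert-butyldimethylsilyl)oxy]-2,4-dimethyl-2-[(triethylsilyl)peroxy]hexyl}-5-methylfuran-2(5H)-one (both quaternary centres not controlled) | O=C1C=CC(C)(CC(C)(OO[Si](CC)(CC)CC)C[C@H](C)CCO[Si](C)(C)C(C)(C)C)O1
F4 | step 9 | 5-[(4R)-2-hydroperoxy-6-hydroxy-2,4-dimethylhexyl]-5-methylfuran-2(5H)-one (both quaternary centres not controlled) | O=C1C=CC(C)(CC(C)(OO)C[C@H](C)CCO)O1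
F5 | step 15 | {(1E,4R)-5-[(3R,4aS,7aS)-3,4a-dimethyl-6-oxohexahydrofuro[3,2-c][1,2]dioxin-3-yl]-2,4-dimethylpent-1-en-1-yl}dimethylalane | C[Al](C)/C=C(\C)C[C@@H](C)C[C@]1(C)C[C@]2(C)OC(=O)C[C@@H]2OO1
F6 | step 15 | (3R,4aS,7aS)-3-[(2R,4E)-5-iodo-2,4-dimethylpent-4-en-1-yl]-3,4a-dimethyltetrahydrofuro[3,2-c][1,2]dioxin-6(3H)-one | I/C=C(\C)C[C@@H](C)C[C@]1(C)C[C@]2(C)OC(=O)C[C@@H]2OO1
F7 | step 15 | 4,4,5,5-tetramethyl-2-[(2Z)-4-phenylbut-2-en-2-yl]-1,3,2-dioxaborolane (boron trans to the benzyl group) | CC1(C)OB(/C(C)=C/Cc2ccccc2)OC1(C)C
F8 | step 14 | (3R,4aS,7aS)-3-[(2R)-4-hydroxy-2-methylpentyl]-3,4a-dimethyltetrahydrofuro[3,2-c][1,2]dioxin-6(3H)-one (carbinol epimers) | CC(O)C[C@@H](C)C[C@]1(C)C[C@]2(C)OC(=O)C[C@@H]2OO1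
F9 | step 14 | (3R,4aS,7aS)-3,4a-dimethyl-3-[(2S)-2-methyl-4-oxopentyl]tetrahydrofuro[3,2-c][1,2]dioxin-6(3H)-one | CC(=O)C[C@@H](C)C[C@]1(C)C[C@]2(C)OC(=O)C[C@@H]2OO1
F0 | step 11 | none | none
F10 | step 5 | tert-butyldimethyl(pent-3-yn-1-yloxy)silane | CC#CCCO[Si](C)(C)C(C)(C)C
F11 | step 5 | {(2E)-5-[(tert-butyldimethylsilyl)oxy]pent-2-en-2-yl}chlorobis(cyclopentadienyl)zirconium | C/C(=C\CCO[Si](C)(C)C(C)(C)C)[Zr](Cl)(C1C=CC=C1)C1C=CC=C1
F12 | step 5 | tert-butyl{[(3E)-4-iodopent-3-en-1-yl]oxy}dimethylsilane | C/C(I)=C\CCO[Si](C)(C)C(C)(C)C
F13 | step 5 | (3E)-4-iodopent-3-enoic acid | C/C(I)=C\CC(=O)O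
F14 | step 5 | tert-butyl{[(3S,5E)-3,5-dimethyl-6-(4,4,5,5-tetramethyl-1,3,2-dioxaborolan-2-yl)hex-5-en-1-yl]oxy}dimethylsilane | CC1(C)OB(/C=C(\C)C[C@H](C)CCO[Si](C)(C)C(C)(C)C)OC1(C)C
A1 | alternative 1 | (3R)-3-methyl-5-oxohexyl (3S)-3-hydroperoxy-4-methylpent-4-enoate | CC(=O)C[C@H](C)CCOC(=O)C[C@H](OO)C(C)=C
A2 | alternative 1 | (3R,4aS,7aS)-3-[(2R)-4-hydroxy-2-methylbutyl]-3,4a-dimethyltetrahydrofuro[3,2-c][1,2]dioxin-6(3H)-one | OCC[C@@H](C)C[C@]1(C)C[C@]2(C)OC(=O)C[C@@H]2OO1
A3 | alternative 2 | (4S,6R)-6-{(2R)-4-[(tert-butyldimethylsilyl)oxy]-2-methylbutyl}-4,6-dimethyl-1,2-dioxan-4-yl diazoacetate | CC(C)(C)[Si](C)(C)OCC[C@@H](C)C[C@]1(C)C[C@](C)(OC(=O)C=[N+]=[N-])COO1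
A4 | alternative 2 | (3R,4aS,7aS)-3-{(2R)-4-[(tert-butyldimethylsilyl)oxy]-2-methylbutyl}-3,4a-dimethyltetrahydrofuro[3,2-c][1,2]dioxin-6(3H)-one | CC(C)(C)[Si](C)(C)OCC[C@@H](C)C[C@]1(C)C[C@]2(C)OC(=O)C[C@@H]2OO1
A5 | alternative 3 | 2-[(3S,4R,6R)-6-[(2R)-4-acetoxy-2-methylbutyl]-4,6-dimethyl-1,2-dioxan-3-yl]acetic acid | CC(=O)OCC[C@@H](C)C[C@]1(C)C[C@@H](C)[C@H](CC(=O)O)OO1
A6 | alternative 3 | (3R)-3-methyl-4-[(3R,4aS,7aS)-3,4a-dimethyl-6-oxohexahydrofuro[3,2-c][1,2]dioxin-3-yl]butyl acetate | CC(=O)OCC[C@@H](C)C[C@]1(C)C[C@]2(C)OC(=O)C[C@@H]2OO1
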